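Rate first. I want one rule for how fast these flasks run, and then I read Tuesday's flask from it.

the same everywhere: free catalyst 0.0200 M

| flask | starting material | coupling partner | time |
|---|---|---|---|
| Monday's | 0.250 M | 0.300 M |  |
| Wednesday's | 0.250 M | 0.450 M |  |
| Tuesday's | 0.0500 M | 0.300 M | 44 h |

- Monday's run (time / h: [target] / M): 7.3: 0.0268; 15: 0.0737; 22: 0.1105; 29: 0.1453; 37: 0.1724; 44: 0.1955
- Wednesday's run (time / h: [target] / M): 7.3: 0.0241; 15: 0.0743; 22: 0.1155; 29: 0.1488; 37: 0.1781; 44: 0.1967

(readings scatter by 0.002 M)

- the exponent of [coupling partner] in the starting rate at the charge of the Monday's run (at the point where two percent of the starting material have become target)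
- target in the Tuesday's run at 44 h, as a share of the starting material charged
- which of these the readings show (the catalyst rests as a dimer / the second partner is lost in pairs / the product binds the substrate / the loaded catalyst dies / the catalyst wakes slowly)

- Overall: starting material + coupling partner -> target, with free catalyst as catalyst.
- Constant volume, constant temperature.
- A reading of a species includes what of it is bound.
- "The second partner" is coupling partner.
- An order is taken over about fifteen percent of the charge, up and down.

In Monday's run the rate is 0.00367 M h⁻¹ up to the first reading and 0.00609 M h⁻¹ up to the second, faster than before. A rate that climbs before it falls is an induction period, so I read a catalyst that wakes slowly. Raising the coupling partner 1.50-fold in Wednesday's run changes the last reading by a ratio of 1.01, which I reckon as an order of 0.0151.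

The late slowing I tie to the starting material, with a rule solved at both ends. Far above a level K the rate stands at a ceiling V, and the clock counts amount made over V. Far below K the run is pseudo-first-order with constant V/K, and the clock counts K/V times the logarithm of the fall. Joined, the time is the lag plus both terms, and the rate is V divided by one plus K/[starting material].

Monday's readings at 15 h, 29 h and 44 h give K = 0.280 M, V = 0.0155 M h⁻¹ and a lag of 3.96 h. K is the half-speed level, the [starting material] at which the rule puts the rate at half of V. The charge divides V by 2.12 on Monday but by 6.61 on Tuesday, so Tuesday's run starts slower, at 0.00235 M h⁻¹ once awake. Solving the joined clock for Tuesday's run, I commit to 87.3 %. Of 44 h, the lag takes 3.96 h, the ceiling term 2.81 h, and the rest runs at 0.0554 h⁻¹.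

The forecast gives an order of 0.05, a share of 89 % and the catalyst wakes slowly, in its words “so the catalyst wakes slowly”. Its share stands above mine, and its order above mine.

The flask gives an order of 0.028, a share of 86.6 % and the catalyst wakes slowly.

    active catalyst + starting material → catalyst-substrate complex (2.740 L mol⁻¹ h⁻¹)
    catalyst-substrate complex + coupling partner → loaded catalyst (28.69 L mol⁻¹ h⁻¹)
    loaded catalyst → target + active catalyst (0.9936 h⁻¹)
    free catalyst → active catalyst (0.2689 h⁻¹)

The forecast's order is 1.79 times the flask's, and its share lies within the margin. The slowness of free catalyst turning into active catalyst moves the readings by 8.3 scatter units, root mean square. Put to Wednesday's run, K, V and the lag from Monday's run place the point where target reaches half of the starting material at 24.5 h, and Wednesday's run reaches it at 24.1 h.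

Readings and results are calculated for substances that don't exist, and the scatter is random.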